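## Analysis of the target

Target 17 is (3R,4aR,7aR)-3,4a-dimethyl-3-(10-phenyldecyl)-4,4a,7,7a-tetrahydrofuro[3,2-c][1,2]dioxin-6(3H)-one, a 1,2-dioxane cis-fused to a γ-lactone. The atoms are numbered along the carbon chain: C1 lactone carbonyl, C2 its CH2, C3 the peroxy CH, C4 the methyl-bearing lactone carbinol carbon, C5 the ring CH2, C6 the methyl-bearing peroxy carbon, C7 the first carbon of the 10-phenyldecyl chain. O1 (on C3) and O2 (on C6) are the peroxide oxygens and O4 is the lactone ring oxygen.

There are three stereocentres, C3 (R), C4 (R) and C6 (R). C3 and C4 are tied together by the cis ring fusion, with O1 and C5 on the same face of the lactone. C6 stands 1,3 to C4 across C5, with its methyl on the dioxane face that carries O4 and C2 and the chain on the face of the C4 methyl and H3.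

The O–O bond does not survive reductants, phosphines, low-valent metals or strong carbon nucleophiles. The β-peroxy lactone can also revert by retro-conjugate addition or fragment under base at C3–H. The peroxide therefore has to come last, with nothing reducing or strongly basic after it.

The difficulty lies in two fully substituted, oxygen-bearing carbons (C4 and C6), of which C6 is remote from any controlling element, and in a long lipophilic chain that offers no handle.

The strategy rests on C4. It is a methyl carbinol carbon whose oxygen O4 is acylated by C1 four atoms away, the pattern of a levulinate ketone that has accepted a carbon nucleophile. If that nucleophile is a 2-substituted allyl unit (C5, C6, the future C6 methyl as =CH2, and the chain already on C6), one C–C bond assembles the whole skeleton, the lactone ring closes, and a 1,1-disubstituted alkene is left exactly where the tertiary C6–O2 bond is needed.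

## Retrosynthetic reasoning

**O1–C3.** Target 17 is a β-peroxy lactone, so the O1–C3 bond is cut as a conjugate addition. This leads back to hydroperoxide 16, a butenolide with the C6–OOH group on its side chain. The cut is made here because the three-atom tether C4–C5–C6 can reach only the butenolide face on which C5 sits. The forward 6-exo-trig addition therefore has to give the cis fusion, and C3 needs no reagent control.

**C6–O2.** The tertiary peroxide of 16 is taken back through its silyl peroxide 15 to the 1,1-disubstituted alkene of butenolide 14. A cobalt-mediated hydrogen-atom transfer followed by oxygen capture places O2 on the more substituted carbon and turns the =CH2 into the C6 methyl in one operation. What this does not give is control of C6: the radical is planar and far from C4, so both C6 epimers must be expected, and the target is separated after ring closure. This is accepted as the price of a very short endgame.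

**C2=C3.** The unsaturation of 14 is removed to give saturated lactone 10, by way of α-selenide 12. Introducing it by selenation and selenoxide elimination is regiochemically unambiguous, because C3 carries the only β-hydrogens.

**C4–C5 and C1–O4 (key disconnection).** Lactone 10 is opened at C1–O4 to hydroxy ester 9 and then cut at C4–C5. This gives methyl levulinate 8 as the C1–C4 electrophile and allylboronate 7 as the C5–C6 nucleophile, already carrying the complete chain. The cut is made at C4–C5 and not at C5–C6 or C6–C7 because it is the only one that creates the C4 stereocentre in the bond-forming event itself. It also uses a catalytic asymmetric ketone allylation, and the tertiary alkoxide it produces lactonises of its own accord.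

**C–B bond of 7.** The boronate is taken back to allyl chloride 6, to be borylated under palladium catalysis. Deprotonating an unfunctionalised chain alkene with a superbase and quenching with a borate was set aside. Such a base cannot be relied on to distinguish the allylic methyl from the allylic methylene, the benzylic CH2 and the arene C–H bonds. With 6, both termini of the allyl unit are equivalent, so no regiochemical question arises.

**Chain assembly.** Chloride 6 is cut at the C7–C8 bond into the symmetric bis-electrophile 3-chloro-2-(chloromethyl)prop-1-ene 4 and Grignard reagent 5. Reagent 5 comes from (9-bromononyl)benzene 3, itself the mono-coupling product of phenylmagnesium bromide 1 with 1,9-dibromononane 2. Both couplings use a symmetric dihalide in excess, so selectivity is a matter of stoichiometry and not of reactivity differences.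

## Alternatives that were turned down

**Alternative 1:** C1 and C6 are treated as the two ends of a cleaved ring double bond. A six-membered carbocycle built from C1–C6, carrying the C4 tertiary hydroxyl, a C3 sulfonate and both methyl groups, would be opened by ozonolysis with reductive work-up. The C4 hydroxyl would trap the new C1 aldehyde as five-membered lactol A1, (2R,3S)-5-hydroxy-2-methyl-2-(2-oxopropyl)oxolan-3-yl methanesulfonate, leaving C6 as a methyl ketone.
- For: all ring carbons and both methyls come from one cheap symmetric precursor. C3 and C4 are set together as a cis diol on a ring. The sulfonate in A1 has the configuration needed to close the dioxane by SN2 with inversion, so C3 would come from a stereospecific substitution.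
- Against: the chain must be added afterwards to the C6 ketone of A1 by an organometallic that has to ignore a lactol and a sulfonate. C6 is then formed without control, as in the chosen route, and the tertiary alcohol still has to be converted into a hydroperoxide by an ionising substitution. The sulfonate is β to C1, so once C1 is at the lactone level E1cB elimination competes in every basic step. The displacement at C3 is at a secondary carbon next to quaternary C4. The opening desymmetrisation has to distinguish two equivalent trisubstituted alkenes.
- Comparison: on C3 this plan is stronger in principle. The chosen strategy obtains C3 from the ring fusion, brings the chain in with the first C–C bond and not the last, and needs roughly half as many operations after its key step.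

**Alternative 2:** C6–O2 is cut in the ionic sense together with O1–C3. A butenolide whose side chain ends in a 2,2-disubstituted epoxide across C6–C7 would be opened at tertiary C6 by a peroxide nucleophile under heteropolyacid catalysis, with inversion. A secondary amine would then trigger the same 6-exo conjugate addition as in the chosen route. The product is A2, (3S,4aR,7aR)-3-(hydroxymethyl)-3,4a-dimethyl-4,4a,7,7a-tetrahydrofuro[3,2-c][1,2]dioxin-6(3H)-one, in which C7 is a primary alcohol.
- For: C6 derives stereospecifically from an epoxide of defined configuration, which is exactly the control the chosen route lacks. Both heteroatom bonds of the dioxane form in one flask.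
- Against: the phenylalkyl chain has to be attached after the peroxide exists, at C7 next to quaternary C6. That excludes substitution and forces oxidation, olefination and a metal-free alkene reduction on a molecule containing an O–O bond. Opening a tertiary centre with inversion competes with ionisation and with attack at primary C7. The enantioenriched 2,2-disubstituted epoxide needs its own asymmetric step on a 1,1-disubstituted alkene, a class where selectivity is usually moderate.
- Comparison: stronger on C6; weaker on convergence and on the number of operations carried out on a peroxide (three or more, against none here). The chosen strategy has the whole skeleton in place before any peroxide oxygen is added and ends at the cyclisation.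

**Alternative 3:** O1–C3 is cut with C3 as a ketone. An open-chain β-keto ester bearing the C6 hydroperoxide and a silyl-protected C4 tertiary alcohol would close to a cyclic peroxyhemiketal. Ionisation with a silyl triflate and silane reduction of the peroxycarbenium ion would deliver hydride to C3, giving A3, methyl 2-[(3R,4R,6R)-4,6-dimethyl-6-(10-phenyldecyl)-4-(triethylsilyloxy)-1,2-dioxan-3-yl]acetate. Desilylation and lactonisation would finish.
- For: C3 would be fixed by stereoelectronically controlled axial attack on a six-membered cation. No butenolide with competing acceptor reactivity is involved. If C6 is made selectively beforehand, all three centres are controlled.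
- Against: C4 and C6, two tetrasubstituted centres 1,3 to each other, must be set independently in an acyclic precursor that also carries a β-keto ester, so the route is long. The dioxane has two quaternary carbons, each forcing one group axial, so the preferred conformation of the cation, and with it the face of hydride delivery, is not clear-cut. A strong Lewis acid acts on a tertiary silyl ether next to the cationic carbon and on a peroxide, which invites ionisation at C4 and O–O fragmentation.
- Comparison: stronger on stereochemical completeness; the chosen strategy is much shorter, and its C3 control is a geometric necessity and not a conformational preference.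

Key step: step 4

Assumption 1: the hand of the bisphosphine is chosen to deliver the (S) adduct from this dialkyl ketone.

Assumption 2: phenylmagnesium bromide is bought as a THF solution.

Remark on C6: nothing in the route controls C6. Both C6 epimers form in step 7 and are carried together as 15 and 16. The target is separated after step 9.

## Route

Step 1
Reactants: 1 phenylmagnesium bromide; 2 1,9-dibromononane
Product: 3 (9-bromononyl)benzene
Conditions: 2 (3 equiv), Li2CuCl4 (3 mol %), THF, 0 °C → rt
Reagents that add atoms: none
Why: Copper-catalysed Kochi-type cross-coupling of an aryl Grignard reagent with a primary alkyl bromide; the excess of symmetric 2 keeps substitution to one end, and unreacted 2 is recovered by distillation.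

Step 2
Reactants: 3 (9-bromononyl)benzene; 4 3-chloro-2-(chloromethyl)prop-1-ene
Product: 6 2-(chloromethyl)-12-phenyldodec-1-ene, via (9-phenylnonyl)magnesium bromide 5 (not isolated)
Conditions: Mg, I2 (cat.), THF, 40 °C; then added slowly to 4 (3 equiv), CuI (5 mol %), THF, −30 → 0 °C
Reagents that add atoms: magnesium, [Mg] (retained only in 5)
Why: Magnesium insertion gives Grignard reagent 5, which undergoes copper-catalysed allylic substitution on 4; since 4 is symmetric, SN2 and SN2' attack give the same 2-substituted allyl chloride, and excess 4 with slow addition at low temperature suppresses a second substitution.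

Step 3
Reactants: 6 2-(chloromethyl)-12-phenyldodec-1-ene
Product: 7 4,4,5,5-tetramethyl-2-(2-methylidene-12-phenyldodecyl)-1,3,2-dioxaborolane
Conditions: B2pin2 (1.1 equiv), Pd2(dba)3 (1 mol %), THF, 60 °C
Reagents that add atoms: bis(pinacolato)diboron, CC1(C)OB(OC1(C)C)B1OC(C)(C)C(C)(C)O1
Why: Palladium-catalysed Miyaura-type borylation of an allylic chloride: oxidative addition to zerovalent palladium gives a π-allyl complex, followed by B–B transmetalation and C–B reductive elimination; the two allyl termini are equivalent, so only one allylboronate can form.

Step 4
Reactants: 8 methyl levulinate (methyl 4-oxopentanoate); 7 4,4,5,5-tetramethyl-2-(2-methylidene-12-phenyldodecyl)-1,3,2-dioxaborolane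
Product: 10 (5S)-5-methyl-5-(2-methylidene-12-phenyldodecyl)oxolan-2-one, via hydroxy ester 9 (not isolated)
Conditions: 8 (1.5 equiv), CuOAc (5 mol %), iPr-DuPhos (6 mol %, its enantiomer chosen for the (S) adduct 9), LiOiPr (0.5 equiv), iPrOH (1 equiv), CH2Cl2, −75 °C; then TsOH·H2O (10 mol %), rt
Reagents that add atoms: none
Why: The copper alkoxide formed from CuOAc and LiOiPr exchanges its alkoxide for the allyl group of 7 and gives a bisphosphine-bound 2-substituted allyl complex of monovalent copper. This nucleophile delivers its γ-carbon to the ketone carbon of 8 in a closed six-membered chair array (C4–C5 formed), and because both ends of the allyl unit are identical CH2 groups the allylic shift has no regiochemical consequence. Protonolysis of the copper alkoxide by iPrOH returns the catalyst and leaves hydroxy ester 9, methyl (4S)-4-hydroxy-4-methyl-6-methylidene-16-phenylhexadecanoate. The C4 oxygen then attacks the ester carbonyl four atoms away and expels methanol, a 5-exo-trig acyl substitution that is helped by the fully substituted C4 (Thorpe–Ingold effect) and completed by the TsOH finish (C1–O4 and the lactone ring formed). The closest known reaction type is the copper–bisphosphine-catalysed enantioselective allylboration of ketones, including γ-keto esters whose adducts lactonise. C4 is the only new stereocentre and is controlled by the chiral bisphosphine, which decides which enantiotopic face of the ketone is presented to the allyl group, since nothing in achiral 7 or 8 biases it. The selectivity needed is the distinction of CH3 from CH2CH2CO2Me, two groups of similar size: the methylene arm is the larger one, the 2-substituent of the allyl unit raises the steric demand of the nucleophile, and the low temperature keeps the ligand-free background addition out. Chemoselectivity for the ketone over the ester follows from the much lower electrophilicity of the ester towards allylcopper at −75 °C.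

Step 5
Reactants: 10 (5S)-5-methyl-5-(2-methylidene-12-phenyldodecyl)oxolan-2-one
Product: 12 (5R)-5-methyl-5-(2-methylidene-12-phenyldodecyl)-3-(phenylselanyl)oxolan-2-one (both C3 epimers), via lithium enolate 11 (not isolated)
Conditions: LiN(iPr)2 (1.1 equiv), THF, −78 °C; PhSeBr (1.05 equiv), −78 °C
Reagents that add atoms: benzeneselenenyl bromide, Br[Se]c1ccccc1; lithium diisopropylamide, CC(C)N([Li])C(C)C (lithium retained only in 11)
Why: Kinetic deprotonation of the γ-lactone gives enolate 11, which is selenenylated at C2 faster than the electrophile adds to the 1,1-disubstituted alkene at −78 °C. C4 is untouched (its descriptor changes only because of CIP priorities), and the configuration at C2 is irrelevant because that centre becomes sp2 in the next step.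

Step 6
Reactants: 12 (5R)-5-methyl-5-(2-methylidene-12-phenyldodecyl)-3-(phenylselanyl)oxolan-2-one
Product: 14 (5R)-5-methyl-5-(2-methylidene-12-phenyldodecyl)furan-2(5H)-one, via selenoxide 13 (not isolated)
Conditions: NaIO4 (2 equiv), NaHCO3, THF/MeOH/H2O, 0 °C → rt
Reagents that add atoms: sodium periodate, [Na+].[O-]I(=O)(=O)=O (oxygen retained only in 13)
Why: Periodate oxidises selenium to selenoxide 13, which undergoes syn elimination at or below room temperature; the only β-hydrogens are on C3, so the double bond must form as C2=C3. Periodate is chosen over peroxide oxidants because it generates no perseleninic acid that could epoxidise the electron-rich alkene.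

Step 7
Reactants: 14 (5R)-5-methyl-5-(2-methylidene-12-phenyldodecyl)furan-2(5H)-one
Product: 15 (5R)-5-methyl-5-[2-methyl-12-phenyl-2-(triethylsilylperoxy)dodecyl]furan-2(5H)-one (both epimers at C6, the peroxy carbon)
Conditions: Co(acac)2 (10 mol %), Et3SiH (2 equiv), O2 (1 atm), ClCH2CH2Cl, rt
Reagents that add atoms: dioxygen, O=O; triethylsilane, CC[SiH](CC)CC
Why: Mukaiyama–Isayama silylperoxidation: a cobalt hydride generated from the divalent cobalt diketonate transfers a hydrogen atom to the terminal CH2, the tertiary C6 radical captures O2, and the cobalt peroxide is silylated by Et3SiH. The electron-rich 1,1-disubstituted alkene, which gives a tertiary radical, should react well ahead of the conjugated 1,2-disubstituted butenolide alkene. The C6 radical is planar and remote from C4, so no facial preference is expected and both C6 epimers should form in comparable amounts.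

Step 8
Reactants: 15 (5R)-5-methyl-5-[2-methyl-12-phenyl-2-(triethylsilylperoxy)dodecyl]furan-2(5H)-one
Product: 16 (5R)-5-(2-hydroperoxy-2-methyl-12-phenyldodecyl)-5-methylfuran-2(5H)-one (both epimers at C6)
Conditions: HCl (conc. aq., cat.), MeOH/CH2Cl2, 0 °C
Reagents that add atoms: none
Why: Acid-catalysed methanolysis of the O–Si bond of a silyl peroxide; the O–O bond, the tertiary C6–O bond and the butenolide should tolerate catalytic HCl at 0 °C for the short time needed.

Step 9
Reactants: 16 (5R)-5-(2-hydroperoxy-2-methyl-12-phenyldodecyl)-5-methylfuran-2(5H)-one
Product: 17 (3R,4aR,7aR)-3,4a-dimethyl-3-(10-phenyldecyl)-4,4a,7,7a-tetrahydrofuro[3,2-c][1,2]dioxin-6(3H)-one (the target)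
Conditions: Et2NH (0.5 equiv), CF3CH2OH, rt; chromatographic separation of the C6 epimers
Reagents that add atoms: none
Why: Amine-promoted intramolecular peroxy-Michael addition (6-exo-trig) of the hydroperoxide to C3 of the butenolide, with the fluorinated alcohol protonating the enolate at C2 without acting as a nucleophile. C3 is set by C4, because the C4–C5–C6 tether reaches only the butenolide face that carries C5, which gives the cis fusion. Both C6 epimers cyclise, and 17 is freed from the material epimeric at C6 at this stage, where the rigid bicycles differ in which C6 substituent is axial; the assignment is made by NOE.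

## Compound list

1 | phenylmagnesium bromide | Br[Mg]c1ccccc1 | starting material
2 | 1,9-dibromononane | BrCCCCCCCCCBr | starting material
3 | (9-bromononyl)benzene | BrCCCCCCCCCc1ccccc1 | intermediate
4 | 3-chloro-2-(chloromethyl)prop-1-ene | C=C(CCl)CCl | starting material
5 | (9-phenylnonyl)magnesium bromide (not isolated) | Br[Mg]CCCCCCCCCc1ccccc1 | intermediate
6 | 2-(chloromethyl)-12-phenyldodec-1-ene | ClCC(=C)CCCCCCCCCCc1ccccc1 | intermediate
7 | 4,4,5,5-tetramethyl-2-(2-methylidene-12-phenyldodecyl)-1,3,2-dioxaborolane | CC1(C)OB(CC(=C)CCCCCCCCCCc2ccccc2)OC1(C)C | intermediate
8 | methyl levulinate (methyl 4-oxopentanoate) | CC(=O)CCC(=O)OC | starting material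
9 | methyl (4S)-4-hydroxy-4-methyl-6-methylidene-16-phenylhexadecanoate (not isolated) | COC(=O)CC[C@](C)(O)CC(=C)CCCCCCCCCCc1ccccc1 | intermediate
10 | (5S)-5-methyl-5-(2-methylidene-12-phenyldodecyl)oxolan-2-one | C=C(CCCCCCCCCCc1ccccc1)C[C@@]1(C)OC(=O)CC1 | intermediate
11 | lithium (5S)-5-methyl-5-(2-methylidene-12-phenyldodecyl)-4,5-dihydrofuran-2-olate (not isolated) | C=C(CCCCCCCCCCc1ccccc1)C[C@@]1(C)OC(O[Li])=CC1 | intermediate
12 | (5R)-5-methyl-5-(2-methylidene-12-phenyldodecyl)-3-(phenylselanyl)oxolan-2-one, both C3 epimers | C=C(CCCCCCCCCCc1ccccc1)C[C@@]1(C)OC(=O)C([Se]c2ccccc2)C1 | intermediate
13 | (5R)-3-(benzeneseleninyl)-5-methyl-5-(2-methylidene-12-phenyldodecyl)oxolan-2-one, mixture of isomers at C3 and Se (not isolated) | C=C(CCCCCCCCCCc1ccccc1)C[C@@]1(C)OC(=O)C([Se](=O)c2ccccc2)C1 | intermediate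
14 | (5R)-5-methyl-5-(2-methylidene-12-phenyldodecyl)furan-2(5H)-one | C=C(CCCCCCCCCCc1ccccc1)C[C@@]1(C)OC(=O)C=C1 | intermediate
15 | (5R)-5-methyl-5-[2-methyl-12-phenyl-2-(triethylsilylperoxy)dodecyl]furan-2(5H)-one, both epimers at the peroxy carbon (C6) | CC[Si](CC)(CC)OOC(C)(CCCCCCCCCCc1ccccc1)C[C@@]1(C)OC(=O)C=C1 | intermediate
16 | (5R)-5-(2-hydroperoxy-2-methyl-12-phenyldodecyl)-5-methylfuran-2(5H)-one, both epimers at the peroxy carbon (C6) | CC(OO)(CCCCCCCCCCc1ccccc1)C[C@@]1(C)OC(=O)C=C1 | intermediate
17 | (3R,4aR,7aR)-3,4a-dimethyl-3-(10-phenyldecyl)-4,4a,7,7a-tetrahydrofuro[3,2-c][1,2]dioxin-6(3H)-one | C[C@@]1(CCCCCCCCCCc2ccccc2)C[C@@]2(C)OC(=O)C[C@H]2OO1 | target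

## Step count and least certain steps

Total: 9 steps. Longest linear sequence: 9 steps (1 and 2 through 3, 6, 7, 10, 12, 14, 15 and 16 to 17); 4 enters in step 2 and 8 in step 4.

**Step 4 (key step).** The most likely failure is insufficient enantiofacial discrimination. The ketone of 8 is flanked by a methyl and an unbranched methylene arm, the class of ketone on which catalytic allylations differentiate least. A slow transmetalation of the hindered boronate would also let unselective background addition contribute. Incomplete lactonisation is a minor concern, covered by the acid finish.

Fallback: stereocontrol by resolution instead of catalysis, setting out from 6 and 8 and bypassing step 3. Zinc dust in THF/saturated aqueous NH4Cl (Barbier conditions) converts 6 in situ into chloro(2-methylidene-12-phenyldodecyl)zinc F1, which adds to the ketone of 8. Acidic work-up lactonises the adduct to racemic 5-methyl-5-(2-methylidene-12-phenyldodecyl)oxolan-2-one F2. Preparative chromatography on a chiral stationary phase then gives 10, where the route is rejoined, and removes the antipode (5R)-5-methyl-5-(2-methylidene-12-phenyldodecyl)oxolan-2-one F3.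

**Step 7.** Hydrogen-atom transfer to the butenolide alkene may compete, leading to reduction or oxygenation at C2/C3. The cobalt may also cleave the new O–O bond and give the tertiary alcohol. The lack of facial control at C6 is not a risk but a certainty, and roughly half of the material is lost at the separation after step 9.

Fallback: ionic Markovnikov functionalisation instead of the radical one, setting out from 14. Anhydrous HBr in CH2Cl2 (−78 → 0 °C, dark) adds to the electron-rich alkene, leaving the electron-poor butenolide alone, and gives (5R)-5-(2-bromo-2-methyl-12-phenyldodecyl)-5-methylfuran-2(5H)-one F4 as both epimers. Silver-assisted perhydrolysis of this tertiary bromide (AgOCOCF3, anhydrous ethereal H2O2, 0 °C) then gives hydroperoxide 16 directly, where the route is rejoined without passing through 15.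

**Step 5.** The electrophilic selenium reagent may add across the 1,1-disubstituted alkene. Proton exchange between 12 and enolate 11 may lead to double selenenylation.

Fallback: sulfur in place of selenium, with a disulfide that is inert to alkenes, setting out from 10. Enolate 11 (LiN(iPr)2, THF, −78 °C) is quenched with PhSSPh to give (5R)-5-methyl-5-(2-methylidene-12-phenyldodecyl)-3-(phenylsulfanyl)oxolan-2-one F5. NaIO4 in aqueous MeOH gives the sulfoxide (5R)-3-(benzenesulfinyl)-5-methyl-5-(2-methylidene-12-phenyldodecyl)oxolan-2-one F6. Thermal syn elimination (toluene, 110 °C, CaCO3) gives butenolide 14, where the route is rejoined.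

**Step 2.** The product is itself an allylic chloride, so a second substitution to the bis-alkylated alkene is possible. Wurtz-type homocoupling of 5 is the other loss.

Fallback: build the 2-substituted allyl unit by alkylating a nucleophilic methallyl synthon, so that over-alkylation cannot occur, setting out from 3. 2-Methylprop-2-en-1-ol is doubly deprotonated (n-BuLi, 2 equiv, TMEDA, Et2O) to the dianion lithium 2-(lithiomethyl)prop-2-en-1-olate F7. This is alkylated on carbon by 3 to give 2-methylidene-12-phenyldodecan-1-ol F8. An Appel chlorination (PPh3, CCl4, CH2Cl2) converts F8 into 6, where the route is rejoined.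

## Further compounds

F1 | step 4 | chloro(2-methylidene-12-phenyldodecyl)zinc | Cl[Zn]CC(=C)CCCCCCCCCCc1ccccc1
F2 | step 4 | racemic 5-methyl-5-(2-methylidene-12-phenyldodecyl)oxolan-2-one | C=C(CCCCCCCCCCc1ccccc1)CC1(C)OC(=O)CC1
F3 | step 4 | (5R)-5-methyl-5-(2-methylidene-12-phenyldodecyl)oxolan-2-one | C=C(CCCCCCCCCCc1ccccc1)C[C@]1(C)OC(=O)CC1
F4 | step 7 | (5R)-5-(2-bromo-2-methyl-12-phenyldodecyl)-5-methylfuran-2(5H)-one, both epimers at the bromine-bearing carbon | CC(Br)(CCCCCCCCCCc1ccccc1)C[C@@]1(C)OC(=O)C=C1
F5 | step 5 | (5R)-5-methyl-5-(2-methylidene-12-phenyldodecyl)-3-(phenylsulfanyl)oxolan-2-one, both C3 epimers | C=C(CCCCCCCCCCc1ccccc1)C[C@@]1(C)OC(=O)C(Sc2ccccc2)C1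
F6 | step 5 | (5R)-3-(benzenesulfinyl)-5-methyl-5-(2-methylidene-12-phenyldodecyl)oxolan-2-one, mixture of isomers at C3 and S | C=C(CCCCCCCCCCc1ccccc1)C[C@@]1(C)OC(=O)C(S(=O)c2ccccc2)C1
F7 | step 2 | lithium 2-(lithiomethyl)prop-2-en-1-olate | [Li]CC(=C)CO[Li]
F8 | step 2 | 2-methylidene-12-phenyldodecan-1-ol | OCC(=C)CCCCCCCCCCc1ccccc1
A1 | alternative 1 | (2R,3S)-5-hydroxy-2-methyl-2-(2-oxopropyl)oxolan-3-yl methanesulfonate | CC(=O)C[C@@]1(C)OC(O)C[C@@H]1OS(C)(=O)=O
A2 | alternative 2 | (3S,4aR,7aR)-3-(hydroxymethyl)-3,4a-dimethyl-4,4a,7,7a-tetrahydrofuro[3,2-c][1,2]dioxin-6(3H)-one | C[C@@]1(CO)C[C@@]2(C)OC(=O)C[C@H]2OO1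
A3 | alternative 3 | methyl 2-[(3R,4R,6R)-4,6-dimethyl-6-(10-phenyldecyl)-4-(triethylsilyloxy)-1,2-dioxan-3-yl]acetate | C[C@@]1(CCCCCCCCCCc2ccccc2)C[C@@](C)(O[Si](CC)(CC)CC)[C@@H](CC(=O)OC)OO1
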